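Summer looks nearly like blue: it has the same 1.30 equiv of partner B, and 0.900 equiv of partner A in place of 1.4 equiv. Dawn differs from summer by partner B, at 2.00 equiv, yet I expected the two to end with different leaders.

| setting | blue | summer | dawn |
|---|---|---|---|
| substrate | 0.050 M | 0.050 M | 0.050 M |
| partner A | 1.4 equiv | 0.900 equiv | 0.900 equiv |
| partner B | 1.3 equiv | 1.30 equiv | 2.00 equiv |
| remark | run made earlier |  |  |
| time |  | 1.0 h | 1.0 h |

- blue (time / min: target / %, open intermediate / %, substrate / %): 1.00: 0.4, 79.0, 20.6; 1.50: 0.5, 85.4, 13.0; 2.50: 2.7, 90.9, 6.7; 4.00: 4.3, 92.1, 3.0; 8.00: 10.8, 88.4, 1.0; 12.0: 15.2, 83.9, 0.3

(each reading ± 0.3 percentage points)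

- a reading or a percentage of target counts all its forms, free or not

- which of these there is most of at the end, counted by the substrate in it, summer (target / open intermediate / substrate)
- which of these there is most of at the end, counted by the substrate in it, dawn (target / open intermediate / substrate)
- the largest of these amounts at the end, in percent of the substrate charged, summer
- the largest of these amounts at the end, in percent of the substrate charged, dawn

In blue at 4.00 min the substrate was down to 3.0%, with open intermediate at 92.1% and target far lower at 4.3%. So I took the first step as finished and reckoned with what it left free. Blue held over one equivalent of both partners, so its readings could not say which one the first step takes. I took partner B, one equivalent per substrate, and then one further partner B and one partner A for each target.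

Summer then had 0.300 equiv of partner B beyond the first equivalent, less than its partner A, so target could reach 30.0%. This target ceiling, the lesser of spare partner B and partner A, names the limiting reagent of the second stage. On this reckoning open intermediate in summer stayed at 70.0% or above, and I expected it to lead.

Dawn's ceiling was 90.0%, from partner A, which stood below its spare partner B. I took target's pace to go with spare partner B times partner A, which gave dawn 2.14 times blue's pace. Blue made 15.2% of target by 12.0 min, so if dawn held that starting pace, I reckoned that half of the substrate in dawn would be target after 18.4 min. That estimate is shorter than 1.0 h, so I expected target to lead dawn, below its ceiling.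

The forecast differed from my reckoning: it gave target at 47% for summer and target at 62% for dawn, with these words: “I assume A is consumed stoichiometrically.”

The flask gave open intermediate at 72.4% in summer and target at 69.1% in dawn.

    substrate + partner B → open intermediate (k = 45.0 L mol⁻¹ min⁻¹)
    partner B + partner A → second intermediate (k = 1.30 L mol⁻¹ min⁻¹)
    open intermediate + second intermediate → target (k = 4.10 L mol⁻¹ min⁻¹)
    crystals ⇌ target, rate k4*(cs4 - [target]) while solid is left; crystals form when [target] > cs4 (solubility = 0.540 mM, k = 2.80 min⁻¹)

Summer's target stayed low because partner B ran short: free partner B was down to 1.37% of its charge at 1.0 h, target stood at 27.6%, and the same run with partner B kept from running short gave 82.9%. After 10.0 h summer came to 30.0%, level with its ceiling of 30.0%, and dawn came to 89.7%, level with 90.0%. Dawn's neighbour with 0.230 equiv of partner A has a ceiling of 23.0%, and after 1.00 h it held 21.7% of target.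

The numbers in the tables are simulated with constants of no real substance; scatter was added.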